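**Plan**

1. Feature (germacrane numbering: ring C1–C10, O-bridge C2/C5, C4=C15H2, C10=C14H2, lactone O–C6 and C7–C11(=C13H2)–C12, tiglate on O–C8): the oxolane O–C2–C3–C4–C5 is the ring tautomer of a ten-membered 5-hydroxy-2-ketone, and C3, C4 and C15 are the three carbons of allene lying between a carbinol carbon (C5) and a ketone carbon (C2).
2. Retrosynthesis: open the hemiketal, exchange the oxidation levels of C2 and C5 (2-hydroxy-5-enone), then cut C4–C5 and C2–C3 together into acid chloride (C5) + allene + aldehyde (C2), a Pd/In acylative allylation that also closes the ten-membered ring.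
3. The seco acid-aldehyde is cut at C8–C9 (asymmetric allylation with a C9/C10/C14/C1/C2 allylstannane) and at C7–C8 and C11–C13 (vinyl conjugate addition with Mannich trapping on the (S)-butenolide that supplies C5, C6, C7, C11, C12).
4. Forward order of rings: lactone (bought as butenolide), then side chain and tiglate, then the ten-membered carbocycle (key step), then the oxolane last by C2 oxidation, C5 reduction and spontaneous hemiketalisation.
5. Stereochemistry: C6 from the chiral pool; C7 by addition trans to the C6 substituent; C8 by (S)-BINOL–Ti catalyst control; C5 by Felkin–Anh (Luche) reduction next to C6–O; C2 by the geometric demand of the bridge.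

Key step: step 12

Assumption: the ten-membered 5-hydroxy-2-ketone is taken to close spontaneously to the 2,5-bridged hemiketal with the 2S configuration, because only a cis-bridged oxolane can span the ring; the C-2 carbinol formed in the key step is carried as an epimer mixture (centre left undefined in its SMILES) and is removed by oxidation.

**Route**

Step 1
Reactants: 1 (S)-5-(hydroxymethyl)furan-2(5H)-one
Product: 2 (S)-5-{[(tert-butyldimethylsilyl)oxy]methyl}furan-2(5H)-one
Conditions: TBSCl, imidazole, DMF, 0 °C → rt
Reagents that add atoms: tert-butyldimethylsilyl chloride, CC(C)(C)[Si](C)(C)Cl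
Why: Standard imidazole-promoted silylation of the primary alcohol, which leaves the C6 stereocentre untouched and provides the bulky group that steers the conjugate addition.

Step 2
Reactants: 2 (S)-5-{[(tert-butyldimethylsilyl)oxy]methyl}furan-2(5H)-one
Product: 4 (3R,4S,5S)-5-{[(tert-butyldimethylsilyl)oxy]methyl}-3-[(dimethylamino)methyl]-4-vinyldihydrofuran-2(3H)-one, via bromomagnesium enolate 3 (not isolated)
Conditions: CH2=CHMgBr, CuBr·SMe2 (10 mol%), THF, −78 °C; then CH2=NMe2+ I−, −78 °C → rt
Reagents that add atoms: vinylmagnesium bromide, C=C[Mg]Br; N,N-dimethylmethyleneiminium iodide (Eschenmoser's salt), C=[N+](C)C.[I-]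
Why: Copper-catalysed conjugate addition should place the vinyl group trans to the C6 silyloxymethyl group (sets C7), and the enolate should then undergo a Mannich reaction anti to the new vinyl group, installing C13 as a masked exocyclic methylene.

Step 3
Reactants: 4 (3R,4S,5S)-5-{[(tert-butyldimethylsilyl)oxy]methyl}-3-[(dimethylamino)methyl]-4-vinyldihydrofuran-2(3H)-one
Product: 6 (2S,3S,4R)-2-{[(tert-butyldimethylsilyl)oxy]methyl}-4-[(dimethylamino)methyl]-5-oxotetrahydrofuran-3-carbaldehyde, via diol 5 (not isolated)
Conditions: OsO4 (2 mol%), NaIO4, 2,6-lutidine, dioxane/H2O (3:1), rt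
Reagents that add atoms: osmium tetroxide (catalytic, reoxidised by periodate), O=[Os](=O)(=O)=O; sodium periodate, [Na+].[O-][I](=O)(=O)=O
Why: Lemieux–Johnson cleavage (dihydroxylation, then periodate glycol scission) should turn the vinyl group into the C8 aldehyde while the lactone, silyl ether and lutidine-buffered amine survive and C7 stays in its stable all-trans arrangement.

Step 4
Reactants: 7 2-(chloromethyl)-3-(trimethylsilyl)prop-1-ene; 8 trimethyl orthoformate
Product: 9 2-(chloromethyl)-4,4-dimethoxybut-1-ene
Conditions: TMSOTf (5 mol%), CH2Cl2, −78 °C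
Reagents that add atoms: none
Why: Hosomi–Sakurai reaction, in which the allylsilane attacks the dimethoxycarbenium ion from the orthoformate in SE2' fashion to give the homoallylic acetal (future C1–C2) and keep the allylic chloride.

Step 5
Reactants: 9 2-(chloromethyl)-4,4-dimethoxybut-1-ene
Product: 10 tributyl(4,4-dimethoxy-2-methylidenebutyl)stannane
Conditions: Bu3SnSnBu3, Pd(PPh3)4 (3 mol%), THF, 60 °C
Reagents that add atoms: hexabutylditin, CCCC[Sn](CCCC)(CCCC)[Sn](CCCC)(CCCC)CCCC
Why: Palladium-catalysed stannylation of an allylic chloride with a distannane (π-allylpalladium, Sn–Sn transmetalation, C–Sn reductive elimination) is a known route to 2-substituted allylstannanes and tolerates the acetal.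

Step 6
Reactants: 6 (2S,3S,4R)-2-{[(tert-butyldimethylsilyl)oxy]methyl}-4-[(dimethylamino)methyl]-5-oxotetrahydrofuran-3-carbaldehyde; 10 tributyl(4,4-dimethoxy-2-methylidenebutyl)stannane
Product: 11 (3R,4R,5S)-5-{[(tert-butyldimethylsilyl)oxy]methyl}-3-[(dimethylamino)methyl]-4-[(1S)-1-hydroxy-5,5-dimethoxy-3-methylidenepentyl]dihydrofuran-2(3H)-one
Conditions: (S)-BINOL (20 mol%), Ti(OiPr)4 (10 mol%), 4 Å MS, CH2Cl2, −20 °C
Reagents that add atoms: none
Why: Keck asymmetric allylation, in which the (S)-BINOL–titanium catalyst should direct the 2-substituted allylstannane to the Si face of the aldehyde, giving the 8S carbinol under catalyst control and joining C8–C9.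

Step 7
Reactants: 11 the 8S homoallylic alcohol from step 6; 12 tigloyl chloride [(E)-2-methylbut-2-enoyl chloride]
Product: 13 (3R,4R,5S)-5-{[(tert-butyldimethylsilyl)oxy]methyl}-3-[(dimethylamino)methyl]-4-[(1S)-5,5-dimethoxy-3-methylidene-1-(tigloyloxy)pentyl]dihydrofuran-2(3H)-one
Conditions: pyridine, DMAP (10 mol%), CH2Cl2, 0 °C → rt
Reagents that add atoms: none
Why: DMAP-catalysed acylation of the secondary alcohol, where the weak base pyridine avoids ketene formation so the E geometry of the tiglate is kept, and capping O–C8 removes the risk of translactonisation.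

Step 8
Reactants: 13 the C-8 tiglate from step 7
Product: 15 (4R,5S)-5-{[(tert-butyldimethylsilyl)oxy]methyl}-4-[(1S)-5,5-dimethoxy-3-methylidene-1-(tigloyloxy)pentyl]-3-methylidenedihydrofuran-2(3H)-one, via trimethylammonium iodide 14 (not isolated)
Conditions: MeI, MeCN, rt; then aq. NaHCO3, EtOAc, rt
Reagents that add atoms: none
Why: Quaternisation of the Mannich base and E1cB (Hofmann-type) elimination, the second half of an Eschenmoser methylenation, should unveil the α-methylene lactone without harming the esters, acetal or silyl ether.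

Step 9
Reactants: 15 the α-methylene lactone silyl ether from step 8
Product: 16 (4R,5S)-5-(hydroxymethyl)-4-[(1S)-5,5-dimethoxy-3-methylidene-1-(tigloyloxy)pentyl]-3-methylidenedihydrofuran-2(3H)-one
Conditions: HF·pyridine, pyridine, THF, 0 °C → rt
Reagents that add atoms: none
Why: Pyridine-buffered fluoride cleavage of the primary TBS ether, to which the acetal, both esters and the Michael-acceptor lactone are stable.

Step 10
Reactants: 16 the primary alcohol from step 9
Product: 18 (2S,3R)-3-[(1S)-5,5-dimethoxy-3-methylidene-1-(tigloyloxy)pentyl]-4-methylidene-5-oxotetrahydrofuran-2-carboxylic acid, via aldehyde 17 (not isolated)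
Conditions: TEMPO (20 mol%), PhI(OAc)2, MeCN/H2O (1:1), rt
Reagents that add atoms: water, O
Why: Oxoammonium (TEMPO/PhI(OAc)2) oxidation should take the primary alcohol through the aldehyde hydrate to the acid, as is usual for CH2OH groups on oxygen-bearing ring carbons, without touching the alkenes or the acetal.

Step 11
Reactants: 18 the lactone carboxylic acid acetal from step 10
Product: 19 (2S,3R)-4-methylidene-3-[(1S)-3-methylidene-5-oxo-1-(tigloyloxy)pentyl]-5-oxotetrahydrofuran-2-carboxylic acid
Conditions: PPTS (20 mol%), acetone/H2O (10:1), rt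
Reagents that add atoms: water, O
Why: Mild acid-catalysed acetal hydrolysis should free the C2 aldehyde, the weak acid and low temperature keeping the β,γ-unsaturated aldehyde out of conjugation.

Step 12
Reactants: 19 the seco acid-aldehyde from step 11; 20 propadiene (allene)
Product: 23 (6S,7R,8S)-2-hydroxy-5-oxo-8-tigloyloxygermacra-4(15),10(14),11(13)-trien-12,6-olide (C-2 epimers), via acid chloride 21 (not isolated), via allylindium species 22 (not isolated)
Conditions: 1-chloro-N,N,2-trimethylprop-1-en-1-amine, CH2Cl2, 0 °C; then syringe-pump addition to Pd(PPh3)4 (10 mol%), InI, allene (1 atm), THF, rt (final 2 mM)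
Reagents that add atoms: none
Why: Proposed new method: Pd(0) inserts into the C–Cl bond of 21, the acylpalladium adds across one C=C of allene 20 with the acyl group going to the central carbon (C4–C5 bond) to give a 2-acyl-π-allylpalladium, and InI reduces this to the nucleophilic 2-acylallylindium 22, which attacks the tethered aldehyde through its CH2 terminus (C2–C3 bond). The closest known reactions are the Pd/In three-component coupling of aryl halides, allenes and aldehydes, the Pd-catalysed acylstannylation of allenes with acid chlorides, and Barbier-type macrocyclisations of 2-(alkoxycarbonyl)allyl metals onto aldehydes; an acid chloride as electrophile and a ring-closing aldehyde have not been combined in this cascade. The ten-membered carbocycle closes by a 10-exo-trig carbonyl allylation, helped by the rigid trans-lactone and by syringe-pump dilution. The only new stereocentre, the C-2 carbinol, is not controlled and need not be, since step 13 oxidises it. The step needs regioselective insertion (acyl on the central allene carbon, the normal outcome because it leads to the π-allyl complex), chemoselective oxidative addition (only the acid chloride reacts with Pd(0), and no allylic position carries a leaving group) and chemoselective addition (allylindium reagents add to aldehydes but not to lactones, enoates or the product enone).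

Step 13
Reactants: 23 the macrocyclic 2-hydroxy-5-enone from step 12
Product: 24 (6S,7R,8S)-2,5-dioxo-8-tigloyloxygermacra-4(15),10(14),11(13)-trien-12,6-olide
Conditions: Dess–Martin periodinane, NaHCO3, CH2Cl2, 0 °C
Reagents that add atoms: none
Why: Dess–Martin oxidation should convert both C-2 epimers into one ketone, the buffered non-basic medium avoiding isomerisation of the exocyclic enone and furan formation from the 1,4-diketone.

Step 14
Reactants: 24 the macrocyclic 2,5-dione from step 13
Product: 26 target (2S,5S,6S,7R,8S)-2,5-epoxy-2-hydroxy-8-tigloyloxygermacra-4(15),10(14),11(13)-trien-12,6-olide, via ring-open keto alcohol 25 (not isolated)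
Conditions: NaBH4, CeCl3·7H2O, MeOH, −78 °C
Reagents that add atoms: none
Why: Luche reduction should attack the more electrophilic α-acyloxy enone carbonyl (C5) in 1,2 fashion with hydride anti to the C6–O bond (polar Felkin–Anh, giving 5S), and the new hydroxyl then adds across the ring to the C2 ketone to form the bridged hemiketal, which also shields C2 from reduction.

**Compound list**

1 | (S)-5-(hydroxymethyl)furan-2(5H)-one | C1=CC(=O)O[C@@H]1CO | starting material
2 | (S)-5-{[(tert-butyldimethylsilyl)oxy]methyl}furan-2(5H)-one | C1=CC(=O)O[C@@H]1CO[Si](C)(C)C(C)(C)C | intermediate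
3 | bromomagnesium enolate of the trans-4-vinyl lactone (not isolated) | C=C[C@H]1C=C(O[Mg]Br)O[C@@H]1CO[Si](C)(C)C(C)(C)C | intermediate
4 | (3R,4S,5S)-5-{[(tert-butyldimethylsilyl)oxy]methyl}-3-[(dimethylamino)methyl]-4-vinyldihydrofuran-2(3H)-one | C=C[C@H]1[C@H](CN(C)C)C(=O)O[C@@H]1CO[Si](C)(C)C(C)(C)C | intermediate
5 | 1,2-diol from dihydroxylation of the vinyl group of 4 (not isolated, carbinol epimers) | OCC(O)[C@H]1[C@H](CN(C)C)C(=O)O[C@@H]1CO[Si](C)(C)C(C)(C)C | intermediate
6 | (2S,3S,4R)-2-{[(tert-butyldimethylsilyl)oxy]methyl}-4-[(dimethylamino)methyl]-5-oxotetrahydrofuran-3-carbaldehyde | O=C[C@H]1[C@H](CN(C)C)C(=O)O[C@@H]1CO[Si](C)(C)C(C)(C)C | intermediate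
7 | 2-(chloromethyl)-3-(trimethylsilyl)prop-1-ene | C=C(CCl)C[Si](C)(C)C | starting material
8 | trimethyl orthoformate | COC(OC)OC | starting material
9 | 2-(chloromethyl)-4,4-dimethoxybut-1-ene | C=C(CCl)CC(OC)OC | intermediate
10 | tributyl(4,4-dimethoxy-2-methylidenebutyl)stannane | C=C(CC(OC)OC)C[Sn](CCCC)(CCCC)CCCC | intermediate
11 | (3R,4R,5S)-5-{[(tert-butyldimethylsilyl)oxy]methyl}-3-[(dimethylamino)methyl]-4-[(1S)-1-hydroxy-5,5-dimethoxy-3-methylidenepentyl]dihydrofuran-2(3H)-one | COC(OC)CC(=C)C[C@H](O)[C@H]1[C@H](CN(C)C)C(=O)O[C@@H]1CO[Si](C)(C)C(C)(C)C | intermediate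
12 | tigloyl chloride, (E)-2-methylbut-2-enoyl chloride | ClC(=O)/C(C)=C/C | starting material
13 | (3R,4R,5S)-5-{[(tert-butyldimethylsilyl)oxy]methyl}-3-[(dimethylamino)methyl]-4-[(1S)-5,5-dimethoxy-3-methylidene-1-(tigloyloxy)pentyl]dihydrofuran-2(3H)-one | COC(OC)CC(=C)C[C@H](OC(=O)/C(C)=C/C)[C@H]1[C@H](CN(C)C)C(=O)O[C@@H]1CO[Si](C)(C)C(C)(C)C | intermediate
14 | N-methyl quaternary ammonium iodide of 13 (not isolated) | COC(OC)CC(=C)C[C@H](OC(=O)/C(C)=C/C)[C@H]1[C@H](C[N+](C)(C)C)C(=O)O[C@@H]1CO[Si](C)(C)C(C)(C)C.[I-] | intermediate
15 | (4R,5S)-5-{[(tert-butyldimethylsilyl)oxy]methyl}-4-[(1S)-5,5-dimethoxy-3-methylidene-1-(tigloyloxy)pentyl]-3-methylidenedihydrofuran-2(3H)-one | COC(OC)CC(=C)C[C@H](OC(=O)/C(C)=C/C)[C@H]1C(=C)C(=O)O[C@@H]1CO[Si](C)(C)C(C)(C)C | intermediate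
16 | (4R,5S)-5-(hydroxymethyl)-4-[(1S)-5,5-dimethoxy-3-methylidene-1-(tigloyloxy)pentyl]-3-methylidenedihydrofuran-2(3H)-one | COC(OC)CC(=C)C[C@H](OC(=O)/C(C)=C/C)[C@H]1C(=C)C(=O)O[C@@H]1CO | intermediate
17 | (2S,3R)-3-[(1S)-5,5-dimethoxy-3-methylidene-1-(tigloyloxy)pentyl]-4-methylidene-5-oxotetrahydrofuran-2-carbaldehyde (not isolated) | COC(OC)CC(=C)C[C@H](OC(=O)/C(C)=C/C)[C@H]1C(=C)C(=O)O[C@@H]1C=O | intermediate
18 | (2S,3R)-3-[(1S)-5,5-dimethoxy-3-methylidene-1-(tigloyloxy)pentyl]-4-methylidene-5-oxotetrahydrofuran-2-carboxylic acid | COC(OC)CC(=C)C[C@H](OC(=O)/C(C)=C/C)[C@H]1C(=C)C(=O)O[C@@H]1C(=O)O | intermediate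
19 | (2S,3R)-4-methylidene-3-[(1S)-3-methylidene-5-oxo-1-(tigloyloxy)pentyl]-5-oxotetrahydrofuran-2-carboxylic acid | O=CCC(=C)C[C@H](OC(=O)/C(C)=C/C)[C@H]1C(=C)C(=O)O[C@@H]1C(=O)O | intermediate
20 | propadiene (allene) | C=C=C | starting material
21 | acid chloride of 19 (not isolated) | O=CCC(=C)C[C@H](OC(=O)/C(C)=C/C)[C@H]1C(=C)C(=O)O[C@@H]1C(=O)Cl | intermediate
22 | 2-acylallylindium(III) chloride iodide derived from 21 and allene (not isolated) | O=CCC(=C)C[C@H](OC(=O)/C(C)=C/C)[C@H]1C(=C)C(=O)O[C@@H]1C(=O)C(=C)C[In](Cl)I | intermediate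
23 | (6S,7R,8S)-2-hydroxy-5-oxo-8-tigloyloxygermacra-4(15),10(14),11(13)-trien-12,6-olide (C-2 epimers) | C=C1C[C@H](OC(=O)/C(C)=C/C)[C@H]2C(=C)C(=O)O[C@@H]2C(=O)C(=C)CC(O)C1 | intermediate
24 | (6S,7R,8S)-2,5-dioxo-8-tigloyloxygermacra-4(15),10(14),11(13)-trien-12,6-olide | C=C1C[C@H](OC(=O)/C(C)=C/C)[C@H]2C(=C)C(=O)O[C@@H]2C(=O)C(=C)CC(=O)C1 | intermediate
25 | (5S,6S,7R,8S)-5-hydroxy-2-oxo-8-tigloyloxygermacra-4(15),10(14),11(13)-trien-12,6-olide (ring-open tautomer, not isolated) | C=C1C[C@H](OC(=O)/C(C)=C/C)[C@H]2C(=C)C(=O)O[C@@H]2[C@@H](O)C(=C)CC(=O)C1 | intermediate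
26 | CNP0307443.2, (2S,5S,6S,7R,8S)-2,5-epoxy-2-hydroxy-8-tigloyloxygermacra-4(15),10(14),11(13)-trien-12,6-olide | C=C1C[C@H](OC(=O)/C(C)=C/C)[C@H]2C(=C)C(=O)O[C@@H]2[C@H]2O[C@@](O)(C1)CC2=C | target

**Count and risks**

Total steps: 14. Longest linear sequence: 12 (steps 1–3 and 6–14, from 1); the stannane branch (steps 4–5) joins at step 6.

Steps most likely to fail:

1. Step 12 (bears the label). The acylallylindium intermediate may be protonated or may oligomerise before the strained ten-membered closure, the acylpalladium may lose CO, or unreacted acid chloride may acylate the allylindium intermolecularly. The fallback makes the two bonds in two known operations instead of one cascade. It sets out from 19, converted to acid chloride 21 as in step 12. Palladium-catalysed acylstannylation of allene 20 with 21 and hexabutylditin, a known three-component addition that puts the acyl group on the central allene carbon and tin on the terminus, should give the isolable 2-acylallylstannane aldehyde F1. BF3·OEt2 at high dilution in CH2Cl2 at −78 °C should then close the ring by intramolecular allylstannane–aldehyde addition, and the route is rejoined at 23.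

2. Step 14. Hydride may be delivered to the C2 ketone or to the wrong face of C5, and the exocyclic enone of 24 may isomerise into the conjugated ene-dione before it is reduced. The fallback reverses the order of the two redox events so that no dione is formed. It sets out from 23: oxazaborolidine-catalysed (CBS) borane reduction of the only ketone present, with the catalyst enantiomer chosen for the 5S carbinol, should give the 2,5-diol F2. TEMPO/PhI(OAc)2 should then oxidise the unhindered, non-allylic C-2 carbinol in preference to the hindered C-5 carbinol next to the lactone oxygen; the keto alcohol 25 closes on its own and the route is rejoined at 26.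

3. Step 6. The tertiary amine may inhibit the titanium catalyst, and catalyst and substrate preferences may be mismatched, giving poor facial selectivity at C8. The fallback replaces catalyst control by a stereoconvergent esterification. It sets out from 6: BF3·OEt2-promoted addition of stannane 10 (excess BF3 ties up the amine, substrate control only) should give 11 together with its C-8 epimer F3. After separation, 11 continues through step 7, while F3 is esterified with tiglic acid under Mitsunobu conditions (PPh3, DIAD), which inverts C8 and gives the tiglate directly; both streams rejoin the route at 13.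

**Further compounds**

F1 | step 12 | 2-acylallylstannane aldehyde, (2S,3R)-lactone bearing a 2-[(tributylstannyl)methyl]acryloyl group at C-2 of the lactone ring and the aldehyde side chain of 19 | O=CCC(=C)C[C@H](OC(=O)/C(C)=C/C)[C@H]1C(=C)C(=O)O[C@@H]1C(=O)C(=C)C[Sn](CCCC)(CCCC)CCCC
F2 | step 14 | (5S,6S,7R,8S)-2,5-dihydroxy-8-tigloyloxygermacra-4(15),10(14),11(13)-trien-12,6-olide (C-2 epimers) | C=C1C[C@H](OC(=O)/C(C)=C/C)[C@H]2C(=C)C(=O)O[C@@H]2[C@@H](O)C(=C)CC(O)C1
F3 | step 6 | C-8 epimer of 11, (3R,4R,5S)-5-{[(tert-butyldimethylsilyl)oxy]methyl}-3-[(dimethylamino)methyl]-4-[(1R)-1-hydroxy-5,5-dimethoxy-3-methylidenepentyl]dihydrofuran-2(3H)-one | COC(OC)CC(=C)C[C@@H](O)[C@H]1[C@H](CN(C)C)C(=O)O[C@@H]1CO[Si](C)(C)C(C)(C)C
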